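Ring A is not carried in as a resorcinol but is built last: its C1–C2 and C5–C6 bonds are made in one Diels–Alder benzannulation between a terminal ynone and a 1,1,3-trioxygenated butadiene. The step exploits the substitution pattern of ring A itself (acyl on C1, free hydroxyl on C2, geranyl ether on C4), which the diene oxygens deliver directly once methanol is lost, so no phenol has to be differentiated. The dienophile is the (R)-α-silyloxy ethynyl ketone made from D-tyrosine, which already holds ring B and the carbinol stereocentre; the diene is the silyl ketene acetal of methyl 3-(geranyloxy)but-2-enoate. Buffered fluoride then releases the target.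

Key step: step 7

Remark: geranyl = (2E)-3,7-dimethylocta-2,6-dien-1-yl and TBS = tert-butyldimethylsilyl; ring A is numbered from the acyl-bearing carbon (C1) via the hydroxylated carbon (C2) to the geranyloxy carbon (C4); the ketene acetal geometry of the diene is drawn (1Z) but is immaterial, since that carbon becomes aromatic.

Step 1
Reactants: 1 D-tyrosine
Product: 4 (R)-2-hydroxy-3-(4-hydroxyphenyl)propanoic acid, via diazonium carboxylate 2 (not isolated), via alpha-lactone 3 (not isolated)
Conditions: NaNO2 (1.5 equiv), 1 M H2SO4 (aq), 0 °C → rt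
Reagents that add atoms: water, O
Why: Diazotisation of an α-amino acid (nitrous acid deamination) with net retention: the neighbouring carboxylate expels N2 from diazonium 2 with inversion to give α-lactone 3, which water opens at the α-carbon with a second inversion, so the (R) configuration of 1 is carried into 4.

Step 2
Reactants: 4 (R)-2-hydroxy-3-(4-hydroxyphenyl)propanoic acid
Product: 6 (R)-2-hydroxy-3-(4-hydroxyphenyl)-N-methoxy-N-methylpropanamide, via benzotriazolyl ester 5 (not isolated)
Conditions: MeNHOMe·HCl, EDC·HCl, HOBt, N-methylmorpholine, DMF, 0 °C → rt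
Reagents that add atoms: N,O-dimethylhydroxylamine hydrochloride, CNOC.Cl
Why: Carbodiimide/HOBt amide coupling to the Weinreb amide: the amine intercepts active ester 5 much faster than the alcohol or phenol hydroxyls do, and an α-hydroxy acid has no oxazolone pathway for racemisation, so the (R) centre is retained.

Step 3
Reactants: 6 (R)-2-hydroxy-3-(4-hydroxyphenyl)-N-methoxy-N-methylpropanamide
Product: 7 (R)-2-(tert-butyldimethylsilyloxy)-3-[4-(tert-butyldimethylsilyloxy)phenyl]-N-methoxy-N-methylpropanamide
Conditions: TBSCl (2.5 equiv), imidazole, DMAP (cat.), DMF, rt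
Reagents that add atoms: tert-butyldimethylsilyl chloride, CC(C)(C)[Si](C)(C)Cl
Why: Imidazole-promoted silylation of the phenol and the secondary alcohol with a silyl chloride; both TBS ethers should withstand the Grignard and cycloaddition steps and are cleaved together at the end.

Step 4
Reactants: 7 (R)-2-(tert-butyldimethylsilyloxy)-3-[4-(tert-butyldimethylsilyloxy)phenyl]-N-methoxy-N-methylpropanamide
Product: 9 (R)-4-(tert-butyldimethylsilyloxy)-5-[4-(tert-butyldimethylsilyloxy)phenyl]pent-1-yn-3-one, via magnesium hemiaminal chelate 8 (not isolated)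
Conditions: HC≡CMgBr (2.5 equiv), THF, 0 °C; inverse quench into cold 1 M HCl
Reagents that add atoms: ethynylmagnesium bromide, C#C[Mg]Br
Why: Weinreb ketone synthesis: the magnesium-chelated tetrahedral adduct 8 does not collapse until the quench, so a single acetylide is delivered, the weakly basic acetylide does not deprotonate the α-carbon, and the acidic inverse quench protonates the released amine before it can add to the ynone.

Step 5
Reactants: 10 geraniol; 11 methyl but-2-ynoate
Product: 12 methyl (2E)-3-(geranyloxy)but-2-enoate
Conditions: PBu3 (10 mol %), CH2Cl2, 0 °C → rt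
Reagents that add atoms: none
Why: Trialkylphosphine-catalysed oxa-Michael addition of an alcohol to a 2-alkynoate: the phosphine–ynoate zwitterion deprotonates geraniol and the resulting phosphonium alkoxide adds to the β-carbon, giving the thermodynamically preferred (E) β-alkoxy enoate under neutral conditions that leave the methyl ester and the acid-sensitive geranyl unit untouched.

Step 6
Reactants: 12 methyl (2E)-3-(geranyloxy)but-2-enoate
Product: 14 (1Z)-3-(geranyloxy)-1-methoxy-1-(trimethylsilyloxy)buta-1,3-diene, via lithium dienolate 13 (not isolated)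
Conditions: LiN(i-Pr)2 (LDA, 1.1 equiv), THF, −78 °C; Me3SiCl, −78 → 0 °C; non-aqueous work-up (pentane, filtration), used crude at once
Reagents that add atoms: chlorotrimethylsilane, C[Si](C)(C)Cl
Why: Kinetic γ-deprotonation of a β-alkoxy crotonate to the extended lithium dienolate 13 followed by O-silylation, the standard preparation of 1-alkoxy-1-silyloxy dienes; at −78 °C the allylic OCH2 is not metalated and the allyl vinyl ether does not rearrange.

Step 7
Reactants: 9 (R)-4-(tert-butyldimethylsilyloxy)-5-[4-(tert-butyldimethylsilyloxy)phenyl]pent-1-yn-3-one; 14 (1Z)-3-(geranyloxy)-1-methoxy-1-(trimethylsilyloxy)buta-1,3-diene (1.5–2 equiv)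
Product: 17 (R)-2-(tert-butyldimethylsilyloxy)-3-[4-(tert-butyldimethylsilyloxy)phenyl]-1-[4-(geranyloxy)-2-hydroxyphenyl]propan-1-one, via cycloadduct 15 (not isolated), via aryl trimethylsilyl ether 16 (not isolated)
Conditions: toluene, −20 °C → rt (not above 25 °C), dark; then aq. citric acid, THF, 0 °C
Reagents that add atoms: none
Why: Normal-electron-demand Diels–Alder cycloaddition of the electron-rich ketene-acetal diene 14 to the electron-poor alkyne of 9, strongly asynchronous (in the limit a Mukaiyama–Michael addition followed by closure onto the silyloxycarbenium carbon): the CH2 terminus of the diene bonds to the unsubstituted alkyne carbon (ring A C5–C6) and the ketene acetal carbon to the acyl-bearing alkyne carbon (ring A C2–C1). The closest known reaction type is the cycloaddition–aromatisation of 3-alkoxy-1-methoxy-1-(silyloxy)butadienes with alkynyl ketones and esters, which gives 2-hydroxy-4-alkoxyaryl carbonyl compounds as single regioisomers. Ring A is closed as a six-membered carbocycle in the [4+2] mode, suprafacial on both components (6-exo-trig for the second bond in the stepwise limit), to give cyclohexa-1,4-diene 15. No lasting stereocentre is formed: the ketal carbon of 15 is planarised when methanol is lost from ring carbons C2 and C5 to give aryl silyl ether 16, whose O–Si bond is hydrolysed on the mildly acidic work-up to the hydrogen-bonded C2 phenol of 17, and the (R) carbinol centre is untouched because the medium contains no base. Regioselectivity is needed and is secured by the polarity match between the nucleophilic CH2 terminus of 14 and the β-carbon of the ynone, reinforced by the unhindered terminal alkyne; chemoselectivity over Claisen rearrangement of the allyl vinyl ether in 14 is needed and is secured by the high dienophilicity of the terminal ynone, which should let the reaction run at or below room temperature. Loss of methanol in place of silanol is also needed and is favoured because the silyloxy oxygen assists ionisation of the C–OMe bond and stays on the ring carbon that becomes aromatic.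

Step 8
Reactants: 17 (R)-2-(tert-butyldimethylsilyloxy)-3-[4-(tert-butyldimethylsilyloxy)phenyl]-1-[4-(geranyloxy)-2-hydroxyphenyl]propan-1-one
Product: 19 (R)-1-[4-(geranyloxy)-2-hydroxyphenyl]-2-hydroxy-3-(4-hydroxyphenyl)propan-1-one (CNP0159413.1), via carbinol monosilyl ether 18 (not isolated)
Conditions: HF·pyridine, pyridine, THF, 0 °C → rt (polypropylene vessel)
Reagents that add atoms: none
Why: Fluoride-mediated cleavage of silyl ethers driven by Si–F bond formation: the aryl silyl ether should go first to give 18 and the α-keto carbinol silyl ether should follow, while the pyridine-buffered, weakly acidic medium neither enolises the α-hydroxy ketone stereocentre nor ionises the allylic aryl ether.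

Compound list
1 | D-tyrosine, (R)-2-amino-3-(4-hydroxyphenyl)propanoic acid | N[C@H](Cc1ccc(O)cc1)C(=O)O | starting material
2 | (R)-1-carboxylato-2-(4-hydroxyphenyl)ethane-1-diazonium (zwitterion) | N#[N+][C@H](Cc1ccc(O)cc1)C(=O)[O-] | intermediate (not isolated)
3 | (S)-3-(4-hydroxybenzyl)oxiran-2-one (α-lactone) | O=C1O[C@H]1Cc1ccc(O)cc1 | intermediate (not isolated)
4 | (R)-2-hydroxy-3-(4-hydroxyphenyl)propanoic acid | OC(=O)[C@H](O)Cc1ccc(O)cc1 | intermediate
5 | 1H-benzotriazol-1-yl (R)-2-hydroxy-3-(4-hydroxyphenyl)propanoate | O=C(On1nnc2ccccc12)[C@H](O)Cc1ccc(O)cc1 | intermediate (not isolated)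
6 | (R)-2-hydroxy-3-(4-hydroxyphenyl)-N-methoxy-N-methylpropanamide | CON(C)C(=O)[C@H](O)Cc1ccc(O)cc1 | intermediate
7 | (R)-2-(tert-butyldimethylsilyloxy)-3-[4-(tert-butyldimethylsilyloxy)phenyl]-N-methoxy-N-methylpropanamide | CON(C)C(=O)[C@H](O[Si](C)(C)C(C)(C)C)Cc1ccc(O[Si](C)(C)C(C)(C)C)cc1 | intermediate
8 | bromomagnesium (4R)-4-(tert-butyldimethylsilyloxy)-5-[4-(tert-butyldimethylsilyloxy)phenyl]-3-[methoxy(methyl)amino]pent-1-yn-3-olate (both epimers at C3) | C#CC(O[Mg]Br)(N(C)OC)[C@H](O[Si](C)(C)C(C)(C)C)Cc1ccc(O[Si](C)(C)C(C)(C)C)cc1 | intermediate (not isolated)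
9 | (R)-4-(tert-butyldimethylsilyloxy)-5-[4-(tert-butyldimethylsilyloxy)phenyl]pent-1-yn-3-one | C#CC(=O)[C@H](O[Si](C)(C)C(C)(C)C)Cc1ccc(O[Si](C)(C)C(C)(C)C)cc1 | intermediate
10 | geraniol, (2E)-3,7-dimethylocta-2,6-dien-1-ol | CC(C)=CCC/C(C)=C/CO | starting material
11 | methyl but-2-ynoate | CC#CC(=O)OC | starting material
12 | methyl (2E)-3-(geranyloxy)but-2-enoate | CC(C)=CCC/C(C)=C/CO/C(C)=C/C(=O)OC | intermediate
13 | lithium 3-(geranyloxy)-1-methoxybuta-1,3-dien-1-olate | CC(C)=CCC/C(C)=C/COC(=C)C=C(OC)O[Li] | intermediate (not isolated)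
14 | (1Z)-3-(geranyloxy)-1-methoxy-1-(trimethylsilyloxy)buta-1,3-diene | CC(C)=CCC/C(C)=C/COC(=C)/C=C(/OC)O[Si](C)(C)C | intermediate
15 | (R)-2-(tert-butyldimethylsilyloxy)-3-[4-(tert-butyldimethylsilyloxy)phenyl]-1-[4-(geranyloxy)-6-methoxy-6-(trimethylsilyloxy)cyclohexa-1,4-dien-1-yl]propan-1-one (both epimers at ring C6) | CC(C)=CCC/C(C)=C/COC1=CC(OC)(O[Si](C)(C)C)C(C(=O)[C@H](O[Si](C)(C)C(C)(C)C)Cc2ccc(O[Si](C)(C)C(C)(C)C)cc2)=CC1 | intermediate (not isolated)
16 | (R)-2-(tert-butyldimethylsilyloxy)-3-[4-(tert-butyldimethylsilyloxy)phenyl]-1-[4-(geranyloxy)-2-(trimethylsilyloxy)phenyl]propan-1-one | CC(C)=CCC/C(C)=C/COc1ccc(C(=O)[C@H](O[Si](C)(C)C(C)(C)C)Cc2ccc(O[Si](C)(C)C(C)(C)C)cc2)c(O[Si](C)(C)C)c1 | intermediate (not isolated)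
17 | (R)-2-(tert-butyldimethylsilyloxy)-3-[4-(tert-butyldimethylsilyloxy)phenyl]-1-[4-(geranyloxy)-2-hydroxyphenyl]propan-1-one | CC(C)=CCC/C(C)=C/COc1ccc(C(=O)[C@H](O[Si](C)(C)C(C)(C)C)Cc2ccc(O[Si](C)(C)C(C)(C)C)cc2)c(O)c1 | intermediate
18 | (R)-2-(tert-butyldimethylsilyloxy)-1-[4-(geranyloxy)-2-hydroxyphenyl]-3-(4-hydroxyphenyl)propan-1-one | CC(C)=CCC/C(C)=C/COc1ccc(C(=O)[C@H](O[Si](C)(C)C(C)(C)C)Cc2ccc(O)cc2)c(O)c1 | intermediate (not isolated)
19 | (R)-1-[4-(geranyloxy)-2-hydroxyphenyl]-2-hydroxy-3-(4-hydroxyphenyl)propan-1-one (CNP0159413.1) | CC(C)=CCC/C(C)=C/COc1ccc(C(=O)[C@H](O)Cc2ccc(O)cc2)c(O)c1 | target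

Total step count: 8. Longest linear sequence: 6 steps (steps 1, 2, 3, 4, 7, 8 from D-tyrosine); the diene arm (steps 5 and 6) joins at step 7.

Steps most likely to fail

1. Step 7. What may go wrong: Claisen rearrangement or hydrolysis of the allyl vinyl ether and ketene acetal of the diene before it is intercepted; arrest at the open-chain conjugate adduct without ring closure; elimination of silanol in place of methanol during aromatisation, which would leave a C2 methyl ether. The fallback sets out from 9 and takes the geranyl group out of the diene. Cycloaddition of 9 with commercial 1-methoxy-1,3-bis(trimethylsilyloxy)buta-1,3-diene has no allyl vinyl ether to protect, so it may be warmed to 60–80 °C in toluene, and should give cycloadduct F1. On aqueous acidic work-up F1 should lose methanol and both trimethylsilyl groups to give resorcinol ketone F2. Mitsunobu etherification of F2 with geraniol 10 (PPh3, DIAD, THF, 0 °C) should take place only at the C4 hydroxyl, because the C2 hydroxyl is hydrogen-bonded to the ketone, and returns to the route at 17.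

2. Step 5. What may go wrong: addition of geraniol at the γ-carbon after phosphine-mediated isomerisation of the ynoate in place of β-addition, or phosphine-induced oligomerisation of the ynoate. The fallback sets out from 10 and uses no phosphine. Geraniol with catalytic NaH (forming geranyl-ONa) is added to commercial methyl buta-2,3-dienoate in THF at 0 °C, where the alkoxide can attack only the central allene carbon. This should give the deconjugated adduct methyl 3-(geranyloxy)but-3-enoate F3, which should isomerise in the basic medium to 12, where the route is rejoined. Any F3 that remains gives the same dienolate 13 in step 6.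

3. Step 4. What may go wrong: conjugate addition of the released N,O-dimethylhydroxylamine or of a second acetylide to the ynone, oligomerisation of the terminal ynone on concentration, or enolisation at the α-carbon during a slow quench. The fallback sets out from 7 and reaches the ketone by oxidation in place of acyl substitution. Reduction with i-Bu2AlH (THF, −78 °C) should give aldehyde F4, used at once. Addition of HC≡CMgBr at −78 °C should give propargylic alcohols F5 as both carbinol epimers, which does not matter because that centre is oxidised. Dess–Martin periodinane (NaHCO3, CH2Cl2, 0 °C) should then give 9 under non-basic conditions with no amine present.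

Further compounds
F1 | step 7 | (R)-2-(tert-butyldimethylsilyloxy)-3-[4-(tert-butyldimethylsilyloxy)phenyl]-1-[6-methoxy-4,6-bis(trimethylsilyloxy)cyclohexa-1,4-dien-1-yl]propan-1-one | C[Si](C)(C)OC1=CC(OC)(O[Si](C)(C)C)C(C(=O)[C@H](O[Si](C)(C)C(C)(C)C)Cc2ccc(O[Si](C)(C)C(C)(C)C)cc2)=CC1
F2 | step 7 | (R)-2-(tert-butyldimethylsilyloxy)-3-[4-(tert-butyldimethylsilyloxy)phenyl]-1-(2,4-dihydroxyphenyl)propan-1-one | Oc1ccc(C(=O)[C@H](O[Si](C)(C)C(C)(C)C)Cc2ccc(O[Si](C)(C)C(C)(C)C)cc2)c(O)c1
F3 | step 5 | methyl 3-(geranyloxy)but-3-enoate | CC(C)=CCC/C(C)=C/COC(=C)CC(=O)OC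
F4 | step 4 | (R)-2-(tert-butyldimethylsilyloxy)-3-[4-(tert-butyldimethylsilyloxy)phenyl]propanal | O=C[C@H](O[Si](C)(C)C(C)(C)C)Cc1ccc(O[Si](C)(C)C(C)(C)C)cc1
F5 | step 4 | (3RS,4R)-4-(tert-butyldimethylsilyloxy)-5-[4-(tert-butyldimethylsilyloxy)phenyl]pent-1-yn-3-ol | C#CC(O)[C@H](O[Si](C)(C)C(C)(C)C)Cc1ccc(O[Si](C)(C)C(C)(C)C)cc1
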